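(The constants used here were chosen freely; the flask was simulated.)

| setting | winter | summer | midnight |
|---|---|---|---|
| E | 0.014 M | 0.014 M | 0.014 M |
| Q | 3.5 mM (held) | 3.5 mM (held) | 3.5 mM (held) |
| Z | 0.1 mol% | 0.1 mol% | 0.1 mol% |
| D | 20 mol% | 20 mol% | 20 mol% |
| temperature | 5 °C | 45 °C | 25 °C |
| time | 6.0 h | 6.0 h | 6.0 h |

- at the start none of L is dissolved
- the list of constants is for 25 °C, to be carried to other temperatures by the activation energies and enthalpies

- which flask leads in amount of X, in percent of the E charged ("all alike" within 1.5 percentage points) (winter / summer / midnight / all alike)
- how much X is there at the end, in percent of the E charged: winter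
- how much X is there at the end, in percent of the E charged: summer
- how much X is there at the end, in percent of the E charged: midnight

    Q ⇌ L, rate k1*(csat - [L]) (k1 = 1.86 × 10⁻⁴ /s, csat = 3.5 mM)
    L + D + G → D + X (k2 = 11.7 /M²/s, Ea2 = 39.0 kJ/mol)
    E + L → E.L (k3 = 0.00104 /M/s, Ea3 = 68.0 kJ/mol)
    E + Z ⇌ Z + G (K4 = 0.402, k4 = 5.13 /M/s, Ea4 = 40.0 kJ/mol, ΔH4 = −70.0 kJ/mol)
    (constants at 25 °C)

The 0.1 mol% of Z was a small charge, and in winter I expected E to reach G slowly, and I left this note for whoever took over the bench. The winter flask held E, Z and D, with no L dissolved at the start. X forms from G with D and L. D is a catalyst, and I took L at its saturation value of 3.5 mM, which makes the step pseudo-first-order in G.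

The constant of that step at 5 °C, times D, saturated L and the time, came to 0.799. I called this the take-off number: the lifetimes of G that fit into the run. Z carried E towards an equilibrium constant of 3.06, and the run covered 0.645 relaxation times of that step, so I put G and X together at 35.8% of the E charged.

If G climbs steadily, its mean is half its final value, and X over G is then half the take-off number. So the next person should find about 10.2% X and 25.6% G in winter. They should leave D alone, since the number is proportional to it. I stopped there: midnight at 2.48 and summer at 6.66 stand higher, and there I did not trust a steady climb.

The forecast gave 11% for winter, a little above mine, with 18% for summer and 26% for midnight. It put midnight in the lead, saying that flask “sits at the optimum”.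

The flasks gave 10.2% in winter, 16.8% in summer and 25.2% at midnight, so midnight led.

At 2.55 h in winter, G was being made 3.74 times as fast as it was used up, each step taken net, and the winter flask ended with L at 0.00291 M, lower than the 3.5 mM I took, and with X over G at 0.391 beside half the take-off number, 0.400. A neighbour like winter but with 5 mol% of D has a take-off number of 0.200, a quarter of winter's, which reckons to 3.25% X, and that neighbour ended with 32.7% G and 3.16% X.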